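**Retrosynthetic overview**
1. The six-carbon chain on C4 of the central oxazole is read as 2-deoxy-L-fucose: carbinol carbon = sugar C1, CH2 = C2, oxygenated carbons = C3 to C5, methyl = C6, tetradecanoate on O4.
2. Enabling feature: O5 and C1 stand 1,5 to each other and can close to a six-membered dihydropyran (L-fucal). Its enol ether O5–C1=C2 stores the C1 carbonyl level and the C2 methylene, hides O5, and leaves C1–H as the only unhindered vinylic C–H next to oxygen, which makes C1 a masked acyl anion.
3. Key disconnection: oxazole C4–pyran C1, by one-pot C–H borylation/Suzuki–Miyaura coupling of 3-O-silyl-4-O-tetradecanoyl-L-fucal with 4-bromo-2-(oxazol-5-ylmethyl)oxazole. The ketone level is chosen because a 1,3-syn diol requires hydride, not the heteroaryl group, to arrive last.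
4. Endgame: hydration of the enol ether to the hemiketal, then a chelation-controlled 1,3-syn reduction that opens the pyran for good and sets the fourth stereocenter. The pyran also distinguishes equatorial allylic O3 from axial O4, which places the ester.
5. Rings: none is built. Both oxazoles are bought and joined through the CH2 group by a C2-selective Negishi coupling. The pyran comes from the chiral pool (C3, C4, C5) and is the only ring cleaved, in the last step.

Key step: step 5

Assumption: the hemiketals are drawn as the anomer with axial hydroxyl and equatorial heteroaryl group; they equilibrate with the other anomer and with the open hydroxy ketone, and all forms converge on the same chelate in the last step.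

**Step 1**
Reactants: 1 5-(chloromethyl)-1,3-oxazole; 2 2,4-dibromo-1,3-oxazole
Product: 4 4-bromo-2-(1,3-oxazol-5-ylmethyl)-1,3-oxazole, via oxazol-5-ylmethylzinc chloride 3 (not isolated)
Conditions: 1, Zn dust (TMSCl-activated), LiCl, THF, 25 °C; then 2 (0.9 equiv), Pd(PPh3)4 (3 mol %), THF, 25 → 40 °C
Reagents that add atoms: zinc, [Zn] (stands only in 3)
Why: LiCl-assisted insertion of zinc into the hetero-benzylic C–Cl bond gives a non-basic organozinc that leaves the acidic oxazole C2–H alone, and the Negishi coupling should occur at C2–Br of 2, the bond flanked by O and N that adds to zerovalent palladium first, as in the C2-selective couplings of 2,4-dihalogenated thiazoles and oxazoles; no stereocenter is involved.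

**Step 2**
Reactants: 5 3,4-di-O-acetyl-L-fucal
Product: 6 L-fucal
Conditions: K2CO3 (0.1 equiv), MeOH, 0 °C → rt
Reagents that add atoms: none
Why: Zemplén-type transesterification removes both acetates under conditions that leave the enol ether and the three stereocenters untouched.

**Step 3**
Reactants: 6 L-fucal
Product: 7 3-O-(tert-butyldimethylsilyl)-L-fucal
Conditions: TBSCl (1.05 equiv), imidazole, DMF, −20 → 0 °C
Reagents that add atoms: tert-butyldimethylsilyl chloride, CC(C)(C)[Si](C)(C)Cl
Why: Regioselective silylation, since the pseudo-equatorial allylic O3–H is far more accessible than the pseudo-axial O4–H next to the C5 methyl group, which is the known behaviour of fucal and galactal toward one equivalent of a bulky silyl chloride; no stereocenter changes.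

**Step 4**
Reactants: 7 3-O-(tert-butyldimethylsilyl)-L-fucal; 8 tetradecanoyl chloride
Product: 9 3-O-(tert-butyldimethylsilyl)-4-O-tetradecanoyl-L-fucal
Conditions: pyridine, DMAP (cat.), CH2Cl2, 0 °C → rt
Reagents that add atoms: none
Why: DMAP-catalysed acylation of the only free hydroxyl group places the tetradecanoate on O4 with retention, and the weakly basic medium should prevent silyl migration.

**Step 5**
Reactants: 9 3-O-(tert-butyldimethylsilyl)-4-O-tetradecanoyl-L-fucal; 4 4-bromo-2-(1,3-oxazol-5-ylmethyl)-1,3-oxazole
Product: 11 1-C-[2-(1,3-oxazol-5-ylmethyl)-1,3-oxazol-4-yl]-3-O-(tert-butyldimethylsilyl)-4-O-tetradecanoyl-L-fucal, via fucal C1 pinacolboronate 10 (not isolated)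
Conditions: [Ir(OMe)(cod)]2 (2 mol %), 4,4'-di-tert-butyl-2,2'-bipyridine (dtbpy, 4 mol %), B2pin2 (1.0 equiv), hexane, 50 °C; volatiles removed in vacuo; then 4 (1.0 equiv), Pd(OAc)2 (3 mol %), SPhos (6 mol %), K3PO4 (3 equiv), THF/H2O 10:1, 50 °C
Reagents that add atoms: bis(pinacolato)diboron, CC1(C)OB(OC1(C)C)B1OC(C)(C)C(C)(C)O1 (its Bpin group stands only in 10)
Why: The trivalent iridium complex Ir(dtbpy)(Bpin)3 cleaves the vinylic C1–H bond of 9 and releases 10 by C–B reductive elimination, after which a Suzuki–Miyaura cycle (oxidative addition of zerovalent palladium into the C4–Br bond of 4, phosphate-assisted transmetalation of the alkenyl boronate, reductive elimination) forges the bond between oxazole C4 and pyran C1. The closest known reaction type is the iridium-catalysed alpha-borylation of gamma-substituted cyclic vinyl ethers, silylated glycals included, followed by cross-coupling of the glycal boronates with aryl and heteroaryl bromides. No ring is closed and no stereocenter is created, and the three stereocenters of the pyran are safe because neither cycle touches an sp3 carbon. The selectivity needed is C1–H over C2–H, secured by the bulky silyloxy group on C3 that shields C2–H and by the ring oxygen that activates C1–H; 4 offers a single C–Br bond, and its acidic CH2 group and oxazole C2–H, which rule out lithium or magnesium reagents, should be left alone by K3PO4 at 50 °C. In one operation an unfunctionalised C–H bond becomes the full carbon skeleton, and 11 already holds the C1 carbonyl level and the C2 methylene (enol ether), the masked C5 hydroxyl (ring oxygen) and the ester on O4, so that only water and one hydride remain to be added.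

**Step 6**
Reactants: 11 1-C-[2-(1,3-oxazol-5-ylmethyl)-1,3-oxazol-4-yl]-3-O-(tert-butyldimethylsilyl)-4-O-tetradecanoyl-L-fucal
Product: 13 1-C-[2-(1,3-oxazol-5-ylmethyl)-1,3-oxazol-4-yl]-4-O-tetradecanoyl-2,6-dideoxy-alpha-L-lyxo-hexopyranose (hemiketal), via silylated hemiketal 12 (not isolated)
Conditions: 48 % aq HF, MeCN, 0 °C → rt
Reagents that add atoms: water, O
Why: Acid-catalysed enol ether hydration (protonation at C2 gives an oxocarbenium ion stabilised by the ring oxygen and the oxazole, water adds at C1) and HF desilylation run in the same medium; the poor leaving group on C3 should hold back Ferrier-type allylic ionisation, the anomeric centre settles under thermodynamic control, and the ester should stay on O4 because the medium is acidic and O5 is tied up in the ring.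

**Step 7**
Reactants: 13 1-C-[2-(1,3-oxazol-5-ylmethyl)-1,3-oxazol-4-yl]-4-O-tetradecanoyl-2,6-dideoxy-alpha-L-lyxo-hexopyranose (hemiketal)
Product: 15 (2S,3R,4S,6R)-2,4,6-trihydroxy-6-[2-(1,3-oxazol-5-ylmethyl)-1,3-oxazol-4-yl]hexan-3-yl tetradecanoate, via diethylboron chelate 14 (not isolated)
Conditions: Et2BOMe (2.2 equiv), THF/MeOH 4:1, 0 °C, 1 h; then −78 °C, NaBH4; AcOH quench; repeated co-evaporation with MeOH
Reagents that add atoms: diethylmethoxyborane, CCB(CC)OC (its BEt2 group stands only in 14)
Why: Narasaka–Prasad reduction, in which Et2BOMe draws the ring–chain equilibrium of 13 into the six-membered boron chelate 14 of the open beta-hydroxy ketone, whose half-chair with the C3 side chain pseudo-equatorial is attacked axially by borohydride, which should set the (R)-carbinol 1,3-syn to the C3 hydroxyl; the ester survives NaBH4 at −78 °C and the acidic, non-oxidative work-up avoids acyl migration.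

**Compound list**
1 | 5-(chloromethyl)-1,3-oxazole | ClCc1cnco1 | starting material
2 | 2,4-dibromo-1,3-oxazole | Brc1coc(Br)n1 | starting material
3 | (1,3-oxazol-5-ylmethyl)zinc chloride (LiCl complex, not isolated) | Cl[Zn]Cc1cnco1 | intermediate
4 | 4-bromo-2-(1,3-oxazol-5-ylmethyl)-1,3-oxazole | Brc1coc(Cc2cnco2)n1 | intermediate
5 | 3,4-di-O-acetyl-L-fucal (1,5-anhydro-2,6-dideoxy-L-lyxo-hex-1-enitol diacetate) | C[C@@H]1OC=C[C@H](OC(C)=O)[C@@H]1OC(C)=O | starting material
6 | L-fucal, (2S,3S,4S)-2-methyl-3,4-dihydro-2H-pyran-3,4-diol | C[C@@H]1OC=C[C@H](O)[C@@H]1O | intermediate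
7 | 3-O-(tert-butyldimethylsilyl)-L-fucal | C[C@@H]1OC=C[C@H](O[Si](C)(C)C(C)(C)C)[C@@H]1O | intermediate
8 | tetradecanoyl (myristoyl) chloride | CCCCCCCCCCCCCC(=O)Cl | starting material
9 | 3-O-(tert-butyldimethylsilyl)-4-O-tetradecanoyl-L-fucal | C[C@@H]1OC=C[C@H](O[Si](C)(C)C(C)(C)C)[C@@H]1OC(=O)CCCCCCCCCCCCC | intermediate
10 | C1 pinacolboronate of 9 (not isolated) | C[C@@H]1OC(B2OC(C)(C)C(C)(C)O2)=C[C@H](O[Si](C)(C)C(C)(C)C)[C@@H]1OC(=O)CCCCCCCCCCCCC | intermediate
11 | 1-C-[2-(1,3-oxazol-5-ylmethyl)-1,3-oxazol-4-yl]-3-O-(tert-butyldimethylsilyl)-4-O-tetradecanoyl-L-fucal | C[C@@H]1OC(c2coc(Cc3cnco3)n2)=C[C@H](O[Si](C)(C)C(C)(C)C)[C@@H]1OC(=O)CCCCCCCCCCCCC | intermediate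
12 | 3-O-silylated pyranose hemiketal, axial anomeric OH (not isolated) | C[C@@H]1O[C@](O)(c2coc(Cc3cnco3)n2)C[C@H](O[Si](C)(C)C(C)(C)C)[C@@H]1OC(=O)CCCCCCCCCCCCC | intermediate
13 | 1-C-heteroaryl-4-O-tetradecanoyl-2,6-dideoxy-alpha-L-lyxo-hexopyranose, hemiketal in equilibrium with the open hydroxy ketone | C[C@@H]1O[C@](O)(c2coc(Cc3cnco3)n2)C[C@H](O)[C@@H]1OC(=O)CCCCCCCCCCCCC | intermediate
14 | O3-diethylboryl chelate of the open-chain beta-hydroxy ketone (not isolated) | CCCCCCCCCCCCCC(=O)O[C@H]([C@H](C)O)[C@@H](OB(CC)CC)CC(=O)c1coc(Cc2cnco2)n1 | intermediate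
15 | (2S,3R,4S,6R)-2,4,6-trihydroxy-6-[2-(1,3-oxazol-5-ylmethyl)-1,3-oxazol-4-yl]hexan-3-yl tetradecanoate | CCCCCCCCCCCCCC(=O)O[C@H]([C@H](C)O)[C@@H](O)C[C@@H](O)c1coc(Cc2cnco2)n1 | target

**Step count**
- Total step count: 7.
- Longest linear sequence: 6 (steps 2 to 7, from 5).

**Steps most likely to fail**

**Step 5.**
- Risk: incomplete or unselective C–H borylation, protodeboronation of the alkenyl boronate before transmetalation, or sluggish oxidative addition into the electron-rich C4–Br bond.
- Fallback (sets out from 6, returns at 11): classical C1 metalation before the ester is in place.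
- 6 would be bis-silylated (TBSOTf, 2,6-lutidine, CH2Cl2) to 3,4-di-O-TBS-L-fucal F1.
- F1 would be deprotonated at C1 (t-BuLi, THF, −78 → 0 °C) to the 1-lithio glycal F2, then quenched with Bu3SnCl to the 1-tributylstannyl glycal F3.
- Stille coupling of F3 with 4 (Pd(PPh3)4, CuI 10 mol %, DMF, 60 °C) should give the bis-silylated heteroaryl glycal F4.
- TBAF in THF would free the heteroaryl glycal diol F5.
- TBSCl/imidazole should again pick the equatorial allylic O3 to give the 3-O-TBS heteroaryl glycal F6.
- Acylation of F6 with 8 as in step 4 leads back to 11.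

**Step 6.**
- Risk: allylic ionisation at C3 with loss of the silyloxy group, acid-induced beta-elimination of the C3 oxygen from the open keto form, or acid-catalysed drift of the acyl group from O4 to O3 once O3 is free.
- Fallback (sets out from 11, returns at 12): replace the proton by an iodonium ion.
- N-iodosuccinimide in MeCN/H2O at 0 °C should add iodine to C2 and water to C1 under neutral conditions, giving the trans-diaxial 2-iodo hemiketal F7.
- Radical deiodination (Bu3SnH, Et3B/air, toluene, 0 °C) would give 12, here isolated.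
- 12 would then be desilylated separately with HF·pyridine in THF to 13.

**Step 7.**
- Risk: slow ring opening of the hemiketal at low temperature, so that reduction takes place outside the chelate with poor facial selectivity; acyl migration during work-up.
- Fallback (sets out from 13, returns at 15): catalyst control instead of substrate control, by Noyori-type asymmetric transfer hydrogenation with RuCl[(R,R)-TsDPEN](p-cymene), HCO2H/Et3N 5:2, EtOAc, rt.
- At room temperature the open heteroaryl ketone is drained from the equilibrium. The (R,R) catalyst should deliver the (R)-carbinol by analogy with aryl alkyl ketones.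
- This fallback makes no new compound (F0).

**Further compounds**
F1 | step 5 | 3,4-di-O-(tert-butyldimethylsilyl)-L-fucal | C[C@@H]1OC=C[C@H](O[Si](C)(C)C(C)(C)C)[C@@H]1O[Si](C)(C)C(C)(C)C
F2 | step 5 | 1-lithio-3,4-di-O-(tert-butyldimethylsilyl)-L-fucal | C[C@@H]1OC([Li])=C[C@H](O[Si](C)(C)C(C)(C)C)[C@@H]1O[Si](C)(C)C(C)(C)C
F3 | step 5 | 1-tributylstannyl-3,4-di-O-(tert-butyldimethylsilyl)-L-fucal | C[C@@H]1OC([Sn](CCCC)(CCCC)CCCC)=C[C@H](O[Si](C)(C)C(C)(C)C)[C@@H]1O[Si](C)(C)C(C)(C)C
F4 | step 5 | 1-C-[2-(1,3-oxazol-5-ylmethyl)-1,3-oxazol-4-yl]-3,4-di-O-(tert-butyldimethylsilyl)-L-fucal | C[C@@H]1OC(c2coc(Cc3cnco3)n2)=C[C@H](O[Si](C)(C)C(C)(C)C)[C@@H]1O[Si](C)(C)C(C)(C)C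
F5 | step 5 | 1-C-[2-(1,3-oxazol-5-ylmethyl)-1,3-oxazol-4-yl]-L-fucal | C[C@@H]1OC(c2coc(Cc3cnco3)n2)=C[C@H](O)[C@@H]1O
F6 | step 5 | 1-C-[2-(1,3-oxazol-5-ylmethyl)-1,3-oxazol-4-yl]-3-O-(tert-butyldimethylsilyl)-L-fucal | C[C@@H]1OC(c2coc(Cc3cnco3)n2)=C[C@H](O[Si](C)(C)C(C)(C)C)[C@@H]1O
F7 | step 6 | 2-iodo hemiketal of 11 (axial iodine on C2, axial hydroxyl on C1) | C[C@@H]1O[C@](O)(c2coc(Cc3cnco3)n2)[C@H](I)[C@H](O[Si](C)(C)C(C)(C)C)[C@@H]1OC(=O)CCCCCCCCCCCCC
F0 | step 7 | none | none
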